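**Retrosynthetic overview** (variabilin numbering: furan C1–C4, chain C5–C20, tetronate C21–C25)
1. The 20E target comes from its 20Z isomer by energy-transfer Z→E isomerisation of the exocyclic enol-ether alkene, the only stereo-element not fixed earlier.
2. The 20Z O-stearoyl tetronate comes from an acyclic α-methyl-β,γ-diketo ester by enol-lactonisation with in-flask O-stearoylation; this is the cyclodehydration of the oxidised last C5 unit presumed for the biogenesis of the tetronic acid.
3. The diketo ester comes from the C1–C20 Grignard reagent and diethyl oxalpropionate (C20–C21 bond).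
4. The C1–C20 bromide comes from ω-hydroxyambliofuran by Ru(OAc)2[(S)-BINAP] hydrogenation (sets C18, the laboratory counterpart of the biosynthetic reduction of the 17,18-alkene); that alcohol comes from ambliofuran (SeO2), made from (E,E)-farnesyl bromide and a 3-furylmethyl Grignard reagent (C5–C6 bond).
5. Ring order: the furan is bought intact in 3-(chloromethyl)furan and never opened; the tetronate is the only ring made, in the penultimate step.

Assumption: the SMILES is taken literally, so C18 is S and the C20=C21 alkene is E (C18 cis to C22, trans to the ring oxygen).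

Step 1
Reactants: 1 3-(chloromethyl)furan; 2 (2E,6E)-farnesyl bromide
Product: 4 ambliofuran [3-((3E,7E)-4,8,12-trimethyltrideca-3,7,11-trien-1-yl)furan], via (furan-3-ylmethyl)magnesium chloride 3 (not isolated)
Conditions: 1, Mg, THF, 0 °C → rt; then 2, Li2CuCl4 (3 mol %), THF, −10 → 0 °C
Reagents that add atoms: none
Why: Kochi-type Li2CuCl4-catalysed coupling of a Grignard reagent with a primary allylic bromide goes by direct SN2 substitution without allylic transposition, so both E alkenes of 2 are carried over unchanged and no stereocentre is formed.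

Step 2
Reactants: 4 ambliofuran
Product: 5 (2E,6E,10E)-13-(furan-3-yl)-2,6,10-trimethyltrideca-2,6,10-trien-1-ol
Conditions: SeO2 (0.3 equiv), t-BuOOH (2.5 equiv), salicylic acid (0.1 equiv), CH2Cl2, 0 °C → rt, stopped near 60 % conversion, 4 recycled
Reagents that add atoms: tert-butyl hydroperoxide, CC(C)(C)OO (supplies the new oxygen through catalytic SeO2, O=[Se]=O)
Why: Sharpless–Umbreit variant of the Riley allylic oxidation (ene reaction, then [2,3]-sigmatropic shift) attacks the trans methyl of the terminal isopropylidene group fastest and gives the E allylic alcohol, while the catalytic SeO2/t-BuOOH system is mild enough for the 3-alkylfuran and partial conversion limits attack at the two internal alkenes.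

Step 3
Reactants: 5 (2E,6E,10E)-13-(furan-3-yl)-2,6,10-trimethyltrideca-2,6,10-trien-1-ol
Product: 6 (2S,6E,10E)-13-(furan-3-yl)-2,6,10-trimethyltrideca-6,10-dien-1-ol
Conditions: H2 (100 atm), Ru(OAc)2[(S)-BINAP] (1 mol %), MeOH, 25 °C
Reagents that add atoms: none
Why: Noyori hydroxyl-directed asymmetric hydrogenation reduces only the alkene that can bind the Ru centre together with the allylic OH, so the two remote trisubstituted alkenes and the furan survive, and the (S)-BINAP complex, assumed to add H2 to the same enantioface as in geraniol → (R)-citronellol, creates the C18 stereocentre as 2S (sense and ee to be checked as the Mosher ester).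

Step 4
Reactants: 6 (2S,6E,10E)-13-(furan-3-yl)-2,6,10-trimethyltrideca-6,10-dien-1-ol
Product: 7 3-[(3E,7E,12S)-13-bromo-4,8,12-trimethyltrideca-3,7-dien-1-yl]furan
Conditions: CBr4, PPh3, CH2Cl2, 0 °C
Reagents that add atoms: carbon tetrabromide, BrC(Br)(Br)Br
Why: Appel reaction (SN2 displacement of the alkoxyphosphonium ion by bromide at the primary carbon) leaves the adjacent C18 stereocentre, the alkenes and the furan untouched.

Step 5
Reactants: 7 3-[(3E,7E,12S)-13-bromo-4,8,12-trimethyltrideca-3,7-dien-1-yl]furan; 8 diethyl oxalpropionate (diethyl 2-methyl-3-oxobutanedioate)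
Product: 11 ethyl (6S,10E,14E)-17-(furan-3-yl)-2,6,10,14-tetramethyl-3,4-dioxoheptadeca-10,14-dienoate, via alkylmagnesium bromide 9 (not isolated), via sodium enolate 10 (not isolated)
Conditions: 7, Mg, THF, 40 °C; separately 8 (3 equiv), NaH (3 equiv), THF, 0 °C; Grignard solution added to the enolate at −78 °C, then −40 °C; quenched cold with aq. NH4Cl
Reagents that add atoms: none
Why: Proposed new method: enolate formation masks the ketone and the vinylogous ester carbonyl of 8, leaving the oxalyl ester as the only electrophilic site, and the tetrahedral adduct should be held as a five-membered magnesium chelate with the neighbouring enolate oxygen until the cold quench, so one acyl substitution gives the diketo ester (closest known reaction types: low-temperature mono-addition of Grignard reagents to dialkyl oxalates and Weinreb-type chelate-controlled ketone synthesis); C18 is not touched and C2 of 11 is an enolised, inconsequential centre.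

Step 6
Reactants: 11 ethyl (6S,10E,14E)-17-(furan-3-yl)-2,6,10,14-tetramethyl-3,4-dioxoheptadeca-10,14-dienoate; 12 stearoyl chloride
Product: 14 (2Z)-2-[(2S,6E,10E)-13-(furan-3-yl)-2,6,10-trimethyltrideca-6,10-dien-1-ylidene]-4-methyl-5-oxo-2,5-dihydrofuran-3-yl octadecanoate, via 20Z tetronic acid 13 (not isolated)
Conditions: DMAP (2.2 equiv), toluene, 100 °C, N2 sweep to remove EtOH; then 12 (1.2 equiv), 0 °C
Reagents that add atoms: none
Why: Proposed new method: DMAP-promoted loss of ethanol from the enolised β-keto ester (the acylketene pathway of DMAP-catalysed β-keto ester transesterification) lets the enol oxygen of the C21 ketone close the five-membered enol lactone, which is the cyclodehydration of an α-methyl-β,γ-diketo acid unit presumed for the biogenesis of the tetronic acid and known as the ketipic acid → pulvinic acid enol-lactonisation; the thermodynamically preferred Z alkene results, and the tetronate anion is then O-acylated by 12 because C3 is blocked by its methyl group.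

Step 7
Reactants: 14 (2Z)-2-[(2S,6E,10E)-13-(furan-3-yl)-2,6,10-trimethyltrideca-6,10-dien-1-ylidene]-4-methyl-5-oxo-2,5-dihydrofuran-3-yl octadecanoate
Product: 15 (2E)-2-[(2S,6E,10E)-13-(furan-3-yl)-2,6,10-trimethyltrideca-6,10-dien-1-ylidene]-4-methyl-5-oxo-2,5-dihydrofuran-3-yl octadecanoate (CNP0018186.1)
Conditions: 2-isopropylthioxanthone (10 mol %), 385 nm LED, rigorously degassed benzene (5 mM), 15 °C, to the photostationary state; normal-phase HPLC (hexane–EtOAc); recovered 14 re-irradiated
Reagents that add atoms: none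
Why: Triplet-sensitised (energy-transfer) Z/E photoisomerisation acts only on the conjugated ylidene-butenolide chromophore (sensitiser triplet energy about 61 kcal/mol, too low for the isolated trisubstituted alkenes or the furan), so only the C20=C21 geometry equilibrates to a photostationary mixture (E share not known in advance) from which the 20E isomer is separated and 14 recycled, with C18 and the 7E,12E alkenes unaffected.

**Compound list**
1 | 3-(chloromethyl)furan | ClCc1ccoc1 | starting material
2 | (2E,6E)-farnesyl bromide, (2E,6E)-1-bromo-3,7,11-trimethyldodeca-2,6,10-triene | CC(C)=CCC/C(C)=C/CC/C(C)=C/CBr | starting material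
3 | (furan-3-ylmethyl)magnesium chloride (not isolated) | Cl[Mg]Cc1ccoc1 | intermediate
4 | ambliofuran, 3-[(3E,7E)-4,8,12-trimethyltrideca-3,7,11-trien-1-yl]furan | CC(C)=CCC/C(C)=C/CC/C(C)=C/CCc1ccoc1 | intermediate
5 | (2E,6E,10E)-13-(furan-3-yl)-2,6,10-trimethyltrideca-2,6,10-trien-1-ol | OC/C(C)=C/CC/C(C)=C/CC/C(C)=C/CCc1ccoc1 | intermediate
6 | (2S,6E,10E)-13-(furan-3-yl)-2,6,10-trimethyltrideca-6,10-dien-1-ol | OC[C@@H](C)CCC/C(C)=C/CC/C(C)=C/CCc1ccoc1 | intermediate
7 | 3-[(3E,7E,12S)-13-bromo-4,8,12-trimethyltrideca-3,7-dien-1-yl]furan | BrC[C@@H](C)CCC/C(C)=C/CC/C(C)=C/CCc1ccoc1 | intermediate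
8 | diethyl oxalpropionate, diethyl 2-methyl-3-oxobutanedioate | CCOC(=O)C(C)C(=O)C(=O)OCC | starting material
9 | [(2S,6E,10E)-13-(furan-3-yl)-2,6,10-trimethyltrideca-6,10-dien-1-yl]magnesium bromide (not isolated) | Br[Mg]C[C@@H](C)CCC/C(C)=C/CC/C(C)=C/CCc1ccoc1 | intermediate
10 | sodium enolate of 8, sodium 1,4-diethoxy-3-methyl-1,4-dioxobut-2-en-2-olate (not isolated) | CCOC(=O)C(C)=C([O-])C(=O)OCC.[Na+] | intermediate
11 | ethyl (6S,10E,14E)-17-(furan-3-yl)-2,6,10,14-tetramethyl-3,4-dioxoheptadeca-10,14-dienoate (C2 epimers, largely enolised) | CCOC(=O)C(C)C(=O)C(=O)C[C@@H](C)CCC/C(C)=C/CC/C(C)=C/CCc1ccoc1 | intermediate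
12 | stearoyl chloride, octadecanoyl chloride | CCCCCCCCCCCCCCCCCC(=O)Cl | starting material
13 | (5Z)-5-[(2S,6E,10E)-13-(furan-3-yl)-2,6,10-trimethyltrideca-6,10-dien-1-ylidene]-4-hydroxy-3-methylfuran-2(5H)-one, (18S,20Z)-variabilin, present as its DMAP salt (not isolated) | OC1=C(C)C(=O)O/C1=C\[C@@H](C)CCC/C(C)=C/CC/C(C)=C/CCc1ccoc1 | intermediate
14 | (2Z)-2-[(2S,6E,10E)-13-(furan-3-yl)-2,6,10-trimethyltrideca-6,10-dien-1-ylidene]-4-methyl-5-oxo-2,5-dihydrofuran-3-yl octadecanoate (20Z isomer) | CCCCCCCCCCCCCCCCCC(=O)OC1=C(C)C(=O)O/C1=C\[C@@H](C)CCC/C(C)=C/CC/C(C)=C/CCc1ccoc1 | intermediate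
15 | (2E)-2-[(2S,6E,10E)-13-(furan-3-yl)-2,6,10-trimethyltrideca-6,10-dien-1-ylidene]-4-methyl-5-oxo-2,5-dihydrofuran-3-yl octadecanoate | CCCCCCCCCCCCCCCCCC(=O)OC1=C(C)C(=O)O/C1=C/[C@@H](C)CCC/C(C)=C/CC/C(C)=C/CCc1ccoc1 | target

**Step count**
Total step count: 7. Longest linear sequence: 7 (1 and 2 to 15; 8 and 12 are bought).

**Steps most likely to fail**

Step 5. The risks are double addition of 9, or collapse of the adduct followed by Dieckmann-type closure of the enolate of 11 to a cyclopentane-1,2,4-trione. Fallback: the ester acyl donor is replaced by an amide made for the purpose. Ethyl propionate (LiN(iPr)2, 2 equiv, THF, −78 °C) is condensed with ethyl N-methoxy-N-methyloxamate at its ester carbonyl to give ethyl 4-[methoxy(methyl)amino]-2-methyl-3,4-dioxobutanoate F1. F1 is deprotonated with NaH and treated with 9 at −40 °C. The N-methoxy chelate cannot collapse before the quench, so only one equivalent of 9 can add. This fallback sets out from 9 and comes back at 11.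

Step 6. The risks are C-acylation to the cyclopentanetrione instead of O-lactonisation, and slow ethanol loss from the ethyl ester. Fallback: the ring is closed at the free-acid oxidation level, as in the classical pulvinic acid synthesis, instead of through the ketene. 11 is hydrolysed under neutral conditions (Me3SnOH, 1,2-dichloroethane, 70 °C). The freed keto acid exists in its ring-closed pseudo-acid form, 4,5-dihydroxy-5-[(2S,6E,10E)-13-(furan-3-yl)-2,6,10-trimethyltrideca-6,10-dien-1-yl]-3-methylfuran-2(5H)-one F2. F2 is dehydrated with (CF3CO)2O/pyridine (CH2Cl2, −20 °C, then aq. NaHCO3) to 13, which is stearoylated with 12 and Et3N at 0 °C to give 14. This fallback sets out from 11 and comes back at 13.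

Step 7. The risks are a photostationary mixture poor in the E isomer, a difficult E/Z separation, and sensitised oxidation of the furan by traces of oxygen. Fallback: the E alkene is built by a stereospecific anti-elimination instead of isomerisation.
- 6 is oxidised (Dess–Martin periodinane, NaHCO3, CH2Cl2, 0 °C) to (2S,6E,10E)-13-(furan-3-yl)-2,6,10-trimethyltrideca-6,10-dienal F3.
- 3-Methyltetronic acid, deprotonated twice (LiN(iPr)2, 2.1 equiv, THF, −78 °C), adds to F3 through C5. After chromatographic removal of the unlike pair this gives the like aldol (5R)-5-[(1R,2S,6E,10E)-13-(furan-3-yl)-1-hydroxy-2,6,10-trimethyltrideca-6,10-dien-1-yl]-4-hydroxy-3-methylfuran-2(5H)-one F4 (the 1S,5S partner serves equally).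
- The enol oxygen is acylated (12, Et3N, CH2Cl2, −78 °C) to (2R)-2-[(1R,2S,6E,10E)-13-(furan-3-yl)-1-hydroxy-2,6,10-trimethyltrideca-6,10-dien-1-yl]-4-methyl-5-oxo-2,5-dihydrofuran-3-yl octadecanoate F5.
- (CF3SO2)2O/pyridine (CH2Cl2, −78 → 0 °C) removes the C20 oxygen and H-21 anti-periplanar, which in the like series can only give the 20E alkene.

This fallback sets out from 6 and comes back at 15.

**Further compounds**
F1 | step 5 | ethyl 4-[methoxy(methyl)amino]-2-methyl-3,4-dioxobutanoate | CCOC(=O)C(C)C(=O)C(=O)N(C)OC
F2 | step 6 | 4,5-dihydroxy-5-[(2S,6E,10E)-13-(furan-3-yl)-2,6,10-trimethyltrideca-6,10-dien-1-yl]-3-methylfuran-2(5H)-one (both C5 epimers) | CC1=C(O)C(O)(C[C@@H](C)CCC/C(C)=C/CC/C(C)=C/CCc2ccoc2)OC1=O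
F3 | step 7 | (2S,6E,10E)-13-(furan-3-yl)-2,6,10-trimethyltrideca-6,10-dienal | O=C[C@@H](C)CCC/C(C)=C/CC/C(C)=C/CCc1ccoc1
F4 | step 7 | (5R)-5-[(1R,2S,6E,10E)-13-(furan-3-yl)-1-hydroxy-2,6,10-trimethyltrideca-6,10-dien-1-yl]-4-hydroxy-3-methylfuran-2(5H)-one | CC1=C(O)[C@@H]([C@H](O)[C@@H](C)CCC/C(C)=C/CC/C(C)=C/CCc2ccoc2)OC1=O
F5 | step 7 | (2R)-2-[(1R,2S,6E,10E)-13-(furan-3-yl)-1-hydroxy-2,6,10-trimethyltrideca-6,10-dien-1-yl]-4-methyl-5-oxo-2,5-dihydrofuran-3-yl octadecanoate | CC1=C(OC(=O)CCCCCCCCCCCCCCCCC)[C@@H]([C@H](O)[C@@H](C)CCC/C(C)=C/CC/C(C)=C/CCc2ccoc2)OC1=O
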